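**Retrosynthetic overview**
1. C11=C12: Wittig union of the triol C15 phosphonium salt 9 with the C25 apocarotenal 19; 19 comes from the ε-C15 phosphonium salt 15 and the C10 dialdehyde 16 (C11'=C12' Wittig).
2. Key bond C6–C7: the dilithiated dienol 7, a vinylogous homoenolate whose carbanion carbon is the normally electrophilic 5-position of a 2,4-dienal, adds to the carbonyl carbon of the non-enolisable α-silyloxy ketone 6 and sets C6.
3. 6 comes from (4R,6R)-actinol 3 by silyl enol ether formation and Rubottom oxidation (sets C5); 7 comes from enynol 1 through stannane 2.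
4. 15 comes from (R)-α-ionone 10: vinyl Grignard addition, allylic oxidation, CBS reduction (sets C3'), acetylation, PPh3·HBr.
5. No ring is formed in the route: both six-membered rings are bought intact (3 and 10) and only decorated.

Assumption: 1, 3, 10 and 16 are purchased (3 and 10 as single enantiomers); all polyene work is done under argon in dim light.

**Route**

Step 1
Reactants: 1 (E)-3-methylpent-2-en-4-yn-1-ol
Product: 2 (2E,4E)-3-methyl-5-(tributylstannyl)penta-2,4-dien-1-ol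
Conditions: Bu3SnH (1.1 eq), PdCl2(PPh3)2 (2 mol %), THF, 0 °C → rt
Reagents that add atoms: tributyltin hydride, CCCC[SnH](CCCC)CCCC
Why: Palladium-catalysed syn-hydrostannation of the terminal alkyne of a conjugated enyne puts tin on the terminal carbon and gives the 4E vinylstannane, while the 2E double bond of 1 is untouched.

Step 2
Reactants: 3 (4R,6R)-4-hydroxy-2,2,6-trimethylcyclohexan-1-one (actinol)
Product: 4 (4R)-2,6,6-trimethyl-1,4-bis(triethylsilyloxy)cyclohex-1-ene
Conditions: Et3SiOTf (2.4 eq), Et3N (4 eq), CH2Cl2, 0 °C → rt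
Reagents that add atoms: triethylsilyl trifluoromethanesulfonate, CC[Si](CC)(CC)OS(=O)(=O)C(F)(F)F
Why: Soft enolisation with O-silylation converts the alcohol into its TES ether and the only enolisable α-position (the C6 methine) into the tetrasubstituted silyl enol ether, which erases the C6 stereocentre on purpose and leaves C4 untouched.

Step 3
Reactants: 4 (4R)-2,6,6-trimethyl-1,4-bis(triethylsilyloxy)cyclohex-1-ene
Product: 6 (2S,4S)-2,6,6-trimethyl-2,4-bis(triethylsilyloxy)cyclohexan-1-one, via silyloxy epoxide 5 (not isolated)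
Conditions: mCPBA (1.1 eq), hexane/CH2Cl2, −20 °C → rt
Reagents that add atoms: 3-chloroperoxybenzoic acid, OOC(=O)c1cccc(Cl)c1
Why: Rubottom oxidation, in which the peracid epoxidises the enol ether on the face opposite the pseudoaxial methyl of the gem-dimethyl carbon in the half-chair with equatorial 4-OTES (the face cis to that group) and epoxide opening with 1,4-silyl shift then gives the α-silyloxy ketone with the new C2–O bond cis to C4–O (2S).

Step 4
Reactants: 2 (2E,4E)-3-methyl-5-(tributylstannyl)penta-2,4-dien-1-ol; 6 (2S,4S)-2,6,6-trimethyl-2,4-bis(triethylsilyloxy)cyclohexan-1-one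
Product: 8 (1S,2S,4S)-1-[(1E,3E)-5-hydroxy-3-methylpenta-1,3-dien-1-yl]-2,6,6-trimethyl-2,4-bis(triethylsilyloxy)cyclohexan-1-ol, via dilithio dienyl alkoxide 7 (not isolated)
Conditions: 2 (1.6 eq), n-BuLi (3.2 eq), THF, −78 °C, 1 h; then 6 (1.0 eq), −78 → −20 °C; H2O quench
Reagents that add atoms: none
Why: O-deprotonation and tin–lithium exchange give 7 with retention of the E,E geometry, a vinylogous homoenolate whose carbanion carbon (future C7) is the normally electrophilic 5-position of the latent dienal, and its 1,2-addition to the carbonyl carbon of non-enolisable 6 takes place trans to the C2 methyl because, in the chair with both OTES groups equatorial, the other face is closed by the two axial α-methyl groups, which sets the 1S carbinol (future 6S, trans-5,6-diol).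

Step 5
Reactants: 8 (1S,2S,4S)-1-[(1E,3E)-5-hydroxy-3-methylpenta-1,3-dien-1-yl]-2,6,6-trimethyl-2,4-bis(triethylsilyloxy)cyclohexan-1-ol
Product: 9 [(2E,4E)-3-methyl-5-[(1S,2S,4S)-1,2,4-trihydroxy-2,6,6-trimethylcyclohexyl]penta-2,4-dien-1-yl]triphenylphosphonium bromide
Conditions: PPh3·HBr (1.5 eq), MeOH/CH2Cl2, 0 °C, 1 h; then rt, 6 h
Reagents that add atoms: triphenylphosphine hydrobromide, [Br-].c1ccccc1[PH+](c1ccccc1)c1ccccc1
Why: Acid-mediated ionisation of the primary dienylic alcohol and capture by PPh3 at the terminal carbon gives the conjugated E,E allylic phosphonium salt (SN1-type salt formation), the excess acid methanolyses both TES ethers, and the tertiary carbinol is expected to survive because its cation is destabilised by the adjacent C–O bond and, once formed, by the phosphonium group.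

Step 6
Reactants: 10 (3E)-4-[(1R)-2,6,6-trimethylcyclohex-2-en-1-yl]but-3-en-2-one ((R)-α-ionone)
Product: 11 (1E,3RS)-3-methyl-1-[(1R)-2,6,6-trimethylcyclohex-2-en-1-yl]penta-1,4-dien-3-ol
Conditions: CH2=CHMgBr (1.3 eq), THF, −20 → 0 °C; H2O quench
Reagents that add atoms: vinylmagnesium bromide, C=C[Mg]Br
Why: Grignard 1,2-addition to the methyl enone gives the tertiary divinyl carbinol (the new carbinol centre is a mixture and is destroyed in step 10) without touching the ring stereocentre.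

Step 7
Reactants: 11 (1E,3RS)-3-methyl-1-[(1R)-2,6,6-trimethylcyclohex-2-en-1-yl]penta-1,4-dien-3-ol
Product: 12 (4R)-4-[(1E,3RS)-3-hydroxy-3-methylpenta-1,4-dien-1-yl]-3,5,5-trimethylcyclohex-2-en-1-one
Conditions: t-BuOOH (5 eq), Pd(OH)2/C (5 mol %), K2CO3 (0.25 eq), CH2Cl2, 4 °C
Reagents that add atoms: tert-butyl hydroperoxide, CC(C)(C)OO
Why: Radical allylic C–H oxidation by tert-butylperoxyl radicals attacks the accessible ring CH2 next to the trisubstituted alkene, as it does in α-ionone itself, and the neopentyl-type doubly allylic methine and the tertiary alcohol are expected to stay intact.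

Step 8
Reactants: 12 (4R)-4-[(1E,3RS)-3-hydroxy-3-methylpenta-1,4-dien-1-yl]-3,5,5-trimethylcyclohex-2-en-1-one
Product: 13 (1R,4R)-4-[(1E,3RS)-3-hydroxy-3-methylpenta-1,4-dien-1-yl]-3,5,5-trimethylcyclohex-2-en-1-ol
Conditions: (S)-2-methyl-CBS-oxazaborolidine (0.2 eq), catecholborane (3 eq), toluene/CH2Cl2, −78 °C; MeOH, then aq. NaOH wash
Reagents that add atoms: none
Why: Corey–Bakshi–Shibata 1,2-reduction in which the (S)-catalyst treats the alkenyl arm as the large group and delivers hydride to the face anti to the axial methyl of the gem-dimethyl carbon (side chain pseudoaxial), a matched case giving the 1R alcohol trans to the side chain (future 3'R), with catecholborane leaving the alkenes alone.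

Step 9
Reactants: 13 (1R,4R)-4-[(1E,3RS)-3-hydroxy-3-methylpenta-1,4-dien-1-yl]-3,5,5-trimethylcyclohex-2-en-1-ol
Product: 14 (1R,4R)-4-[(1E,3RS)-3-hydroxy-3-methylpenta-1,4-dien-1-yl]-3,5,5-trimethylcyclohex-2-en-1-yl acetate
Conditions: Ac2O (1.5 eq), pyridine, CH2Cl2, 0 °C → rt
Reagents that add atoms: acetic anhydride, CC(=O)OC(C)=O
Why: Selective acylation of the secondary alcohol (the hindered tertiary carbinol does not react) masks the acid-labile ring allylic alcohol for the next step.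

Step 10
Reactants: 14 (1R,4R)-4-[(1E,3RS)-3-hydroxy-3-methylpenta-1,4-dien-1-yl]-3,5,5-trimethylcyclohex-2-en-1-yl acetate
Product: 15 [(2E,4E)-5-[(1R,4R)-4-acetoxy-2,6,6-trimethylcyclohex-2-en-1-yl]-3-methylpenta-2,4-dien-1-yl]triphenylphosphonium bromide
Conditions: PPh3·HBr (1.05 eq), CH2Cl2, 0 °C → rt; crystallise the 2E salt
Reagents that add atoms: triphenylphosphine hydrobromide, [Br-].c1ccccc1[PH+](c1ccccc1)c1ccccc1
Why: The tertiary divinyl carbinol ionises far more readily than the allylic acetate and PPh3 captures the pentadienyl cation at the terminal vinyl carbon (SN1' salt formation with allylic transposition), giving mainly the conjugated 2E,4E salt.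

Step 11
Reactants: 15 [(2E,4E)-5-[(1R,4R)-4-acetoxy-2,6,6-trimethylcyclohex-2-en-1-yl]-3-methylpenta-2,4-dien-1-yl]triphenylphosphonium bromide; 16 (2E,4E,6E)-2,7-dimethylocta-2,4,6-trienedial
Product: 19 (3R,6R)-3-hydroxy-12'-apo-ε-caroten-12'-al, via acetoxy ylide 17 (not isolated), via acetoxy apocarotenal 18 (not isolated)
Conditions: 16 (2 eq), NaOMe (1.1 eq, slow addition), MeOH/CH2Cl2, −10 °C; then NaOMe (0.5 eq), rt, 2 h; then heptane, 90 °C, 1 h
Reagents that add atoms: none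
Why: Wittig olefination of the semi-stabilised ylide with excess dialdehyde stops at mono-olefination (the product aldehyde is less electrophilic), methoxide then removes the acetate by transesterification, and heating isomerises the hindered Z isomer of the new double bond to E.

Step 12
Reactants: 9 [(2E,4E)-3-methyl-5-[(1S,2S,4S)-1,2,4-trihydroxy-2,6,6-trimethylcyclohexyl]penta-2,4-dien-1-yl]triphenylphosphonium bromide; 19 (3R,6R)-3-hydroxy-12'-apo-ε-caroten-12'-al
Product: 21 (all-E,3S,5S,6S,3'R,6'R)-5,6-dihydro-β,ε-carotene-3,5,6,3'-tetrol (CNP0219917.1), via triol ylide 20 (not isolated)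
Conditions: 9 (1.3 eq), NaOMe (2 eq), MeOH/CH2Cl2, 0 °C → rt; then EtOAc, 70 °C, 2 h; crystallise
Reagents that add atoms: none
Why: Wittig olefination tolerates the free hydroxyl groups and forms C11=C12, thermal isomerisation converts the hindered 11Z isomer to all-E, and no stereocentre is touched.

**Compound list**
1 | (E)-3-methylpent-2-en-4-yn-1-ol | C#C/C(C)=C/CO | starting material
2 | (2E,4E)-3-methyl-5-(tributylstannyl)penta-2,4-dien-1-ol | CCCC[Sn](CCCC)(CCCC)/C=C/C(C)=C/CO | intermediate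
3 | (4R,6R)-4-hydroxy-2,2,6-trimethylcyclohexan-1-one (actinol) | O=C1C(C)(C)C[C@H](O)C[C@H]1C | starting material
4 | (4R)-2,6,6-trimethyl-1,4-bis(triethylsilyloxy)cyclohex-1-ene | CC[Si](CC)(CC)OC1=C(C)C[C@@H](O[Si](CC)(CC)CC)CC1(C)C | intermediate
5 | (1S,4S,6S)-2,2,6-trimethyl-1,4-bis(triethylsilyloxy)-7-oxabicyclo[4.1.0]heptane (oxirane oxygen cis to the 4-silyloxy group) | CC[Si](CC)(CC)O[C@@]12C(C)(C)C[C@H](O[Si](CC)(CC)CC)C[C@]1(C)O2 | intermediate
6 | (2S,4S)-2,6,6-trimethyl-2,4-bis(triethylsilyloxy)cyclohexan-1-one | O=C1C(C)(C)C[C@H](O[Si](CC)(CC)CC)C[C@]1(C)O[Si](CC)(CC)CC | intermediate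
7 | lithium (2E,4E)-5-lithio-3-methylpenta-2,4-dien-1-olate | [Li]/C=C/C(C)=C/CO[Li] | intermediate
8 | (1S,2S,4S)-1-[(1E,3E)-5-hydroxy-3-methylpenta-1,3-dien-1-yl]-2,6,6-trimethyl-2,4-bis(triethylsilyloxy)cyclohexan-1-ol | OC/C=C(C)/C=C/[C@]1(O)C(C)(C)C[C@H](O[Si](CC)(CC)CC)C[C@]1(C)O[Si](CC)(CC)CC | intermediate
9 | [(2E,4E)-3-methyl-5-[(1S,2S,4S)-1,2,4-trihydroxy-2,6,6-trimethylcyclohexyl]penta-2,4-dien-1-yl]triphenylphosphonium bromide | [Br-].c1ccccc1[P+](c1ccccc1)(c1ccccc1)C/C=C(C)/C=C/[C@]1(O)C(C)(C)C[C@H](O)C[C@]1(C)O | intermediate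
10 | (3E)-4-[(1R)-2,6,6-trimethylcyclohex-2-en-1-yl]but-3-en-2-one ((R)-α-ionone) | CC1=CCCC(C)(C)[C@H]1/C=C/C(C)=O | starting material
11 | (1E,3RS)-3-methyl-1-[(1R)-2,6,6-trimethylcyclohex-2-en-1-yl]penta-1,4-dien-3-ol | CC1=CCCC(C)(C)[C@H]1/C=C/C(C)(O)C=C | intermediate
12 | (4R)-4-[(1E,3RS)-3-hydroxy-3-methylpenta-1,4-dien-1-yl]-3,5,5-trimethylcyclohex-2-en-1-one | CC1=CC(=O)CC(C)(C)[C@H]1/C=C/C(C)(O)C=C | intermediate
13 | (1R,4R)-4-[(1E,3RS)-3-hydroxy-3-methylpenta-1,4-dien-1-yl]-3,5,5-trimethylcyclohex-2-en-1-ol | CC1=C[C@H](O)CC(C)(C)[C@H]1/C=C/C(C)(O)C=C | intermediate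
14 | (1R,4R)-4-[(1E,3RS)-3-hydroxy-3-methylpenta-1,4-dien-1-yl]-3,5,5-trimethylcyclohex-2-en-1-yl acetate | CC1=C[C@H](OC(C)=O)CC(C)(C)[C@H]1/C=C/C(C)(O)C=C | intermediate
15 | [(2E,4E)-5-[(1R,4R)-4-acetoxy-2,6,6-trimethylcyclohex-2-en-1-yl]-3-methylpenta-2,4-dien-1-yl]triphenylphosphonium bromide | CC1=C[C@H](OC(C)=O)CC(C)(C)[C@H]1/C=C/C(C)=C/C[P+](c1ccccc1)(c1ccccc1)c1ccccc1.[Br-] | intermediate
16 | (2E,4E,6E)-2,7-dimethylocta-2,4,6-trienedial | O=C/C(C)=C/C=C/C=C(C)/C=O | starting material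
17 | ylide of 15 (acetoxy ε-C15 triphenylphosphonium ylide) | CC1=C[C@H](OC(C)=O)CC(C)(C)[C@H]1/C=C/C(C)=C/[CH-][P+](c1ccccc1)(c1ccccc1)c1ccccc1 | intermediate
18 | (3R,6R)-3-acetoxy-12'-apo-ε-caroten-12'-al | CC1=C[C@H](OC(C)=O)CC(C)(C)[C@H]1/C=C/C(C)=C/C=C/C(C)=C/C=C/C=C(C)/C=O | intermediate
19 | (3R,6R)-3-hydroxy-12'-apo-ε-caroten-12'-al | CC1=C[C@H](O)CC(C)(C)[C@H]1/C=C/C(C)=C/C=C/C(C)=C/C=C/C=C(C)/C=O | intermediate
20 | ylide of 9 (triol C15 triphenylphosphonium ylide) | c1ccccc1[P+](c1ccccc1)(c1ccccc1)[CH-]/C=C(C)/C=C/[C@]1(O)C(C)(C)C[C@H](O)C[C@]1(C)O | intermediate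
21 | (all-E,3S,5S,6S,3'R,6'R)-5,6-dihydro-β,ε-carotene-3,5,6,3'-tetrol | CC1=C[C@H](O)CC(C)(C)[C@H]1/C=C/C(C)=C/C=C/C(C)=C/C=C/C=C(C)/C=C/C=C(C)/C=C/[C@]1(O)C(C)(C)C[C@H](O)C[C@]1(C)O | target

**Totals and risks**

Total step count: 12. Longest linear sequence: 7 steps (10 → 21, steps 6 to 12). The other branches are shorter: 3 → 21 in 5 steps and 1 → 21 in 4 steps.

Most likely to fail, step 4. The ketone is fully substituted at both α-carbons, so addition may be slow, and the facial preference rests on a conformational argument rather than a direct precedent. Fallback, from 6 (with 1) back to 8: 1 is doubly lithiated (n-BuLi, 2 eq, THF, −78 °C) to lithium (E)-5-lithio-3-methylpent-2-en-4-yn-1-olate F1, a much smaller sp carbanion that still acts as a reversed-polarity β-acylvinyl equivalent. It adds to 6 on the same face to give the enynyl carbinol (1R,2S,4S)-1-[(E)-5-hydroxy-3-methylpent-3-en-1-yn-1-yl]-2,6,6-trimethyl-2,4-bis(triethylsilyloxy)cyclohexan-1-ol F2. Hydroxyl-directed trans-hydroalumination of the propargylic triple bond with NaAlH2(OCH2CH2OMe)2 in THF at 0 °C then gives the E alkene and returns to 8.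

Second, step 7. The electron-rich divinyl carbinol side chain may compete for the peroxyl radical, and the doubly allylic methine may be attacked. Fallback, from 10 back to 13:
- 10 is masked (ethylene glycol, HC(OMe)3, cat. TsOH) as the ketal 2-methyl-2-[(E)-2-[(1R)-2,6,6-trimethylcyclohex-2-en-1-yl]ethenyl]-1,3-dioxolane F3.
- The same t-BuOOH oxidation gives the oxo ketal (4R)-3,5,5-trimethyl-4-[(E)-2-(2-methyl-1,3-dioxolan-2-yl)ethenyl]cyclohex-2-en-1-one F4.
- CBS reduction as in step 8 gives the hydroxy ketal (1R,4R)-3,5,5-trimethyl-4-[(E)-2-(2-methyl-1,3-dioxolan-2-yl)ethenyl]cyclohex-2-en-1-ol F5.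
- Mild hydrolysis (PPTS, acetone/H2O) releases (3E)-4-[(1R,4R)-4-hydroxy-2,6,6-trimethylcyclohex-2-en-1-yl]but-3-en-2-one F6.
- CH2=CHMgBr (2.5 eq, THF, −20 °C) converts F6 into 13.

Third, step 5. Acid may ionise the tertiary dienylic carbinol before the phosphonium group is in place. Fallback, from 8 back to 9, with no acid: Appel bromination (CBr4, PPh3, CH2Cl2, −20 °C) of the primary allylic alcohol gives (1S,2S,4S)-1-[(1E,3E)-5-bromo-3-methylpenta-1,3-dien-1-yl]-2,6,6-trimethyl-2,4-bis(triethylsilyloxy)cyclohexan-1-ol F7. SN2 displacement with PPh3 (EtOAc, rt) gives [(2E,4E)-5-[(1S,2S,4S)-1-hydroxy-2,6,6-trimethyl-2,4-bis(triethylsilyloxy)cyclohexyl]-3-methylpenta-2,4-dien-1-yl]triphenylphosphonium bromide F8. Buffered HF·pyridine in THF/pyridine then removes both silyl groups and gives 9.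

**Further compounds**
F1 | step 4 | lithium (E)-5-lithio-3-methylpent-2-en-4-yn-1-olate | [Li]C#C/C(C)=C/CO[Li]
F2 | step 4 | (1R,2S,4S)-1-[(E)-5-hydroxy-3-methylpent-3-en-1-yn-1-yl]-2,6,6-trimethyl-2,4-bis(triethylsilyloxy)cyclohexan-1-ol | OC/C=C(C)/C#C[C@]1(O)C(C)(C)C[C@H](O[Si](CC)(CC)CC)C[C@]1(C)O[Si](CC)(CC)CC
F3 | step 7 | 2-methyl-2-[(E)-2-[(1R)-2,6,6-trimethylcyclohex-2-en-1-yl]ethenyl]-1,3-dioxolane | CC1=CCCC(C)(C)[C@H]1/C=C/C1(C)OCCO1
F4 | step 7 | (4R)-3,5,5-trimethyl-4-[(E)-2-(2-methyl-1,3-dioxolan-2-yl)ethenyl]cyclohex-2-en-1-one | CC1=CC(=O)CC(C)(C)[C@H]1/C=C/C1(C)OCCO1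
F5 | step 7 | (1R,4R)-3,5,5-trimethyl-4-[(E)-2-(2-methyl-1,3-dioxolan-2-yl)ethenyl]cyclohex-2-en-1-ol | CC1=C[C@H](O)CC(C)(C)[C@H]1/C=C/C1(C)OCCO1
F6 | step 7 | (3E)-4-[(1R,4R)-4-hydroxy-2,6,6-trimethylcyclohex-2-en-1-yl]but-3-en-2-one | CC1=C[C@H](O)CC(C)(C)[C@H]1/C=C/C(C)=O
F7 | step 5 | (1S,2S,4S)-1-[(1E,3E)-5-bromo-3-methylpenta-1,3-dien-1-yl]-2,6,6-trimethyl-2,4-bis(triethylsilyloxy)cyclohexan-1-ol | BrC/C=C(C)/C=C/[C@]1(O)C(C)(C)C[C@H](O[Si](CC)(CC)CC)C[C@]1(C)O[Si](CC)(CC)CC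
F8 | step 5 | [(2E,4E)-5-[(1S,2S,4S)-1-hydroxy-2,6,6-trimethyl-2,4-bis(triethylsilyloxy)cyclohexyl]-3-methylpenta-2,4-dien-1-yl]triphenylphosphonium bromide | [Br-].c1ccccc1[P+](c1ccccc1)(c1ccccc1)C/C=C(C)/C=C/[C@]1(O)C(C)(C)C[C@H](O[Si](CC)(CC)CC)C[C@]1(C)O[Si](CC)(CC)CC
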